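The constants belong to no real substance; what happens was integrated by code.

The nucleophile in these flasks had two jobs: it attacked the electrophile, and it then took up the acid set free by that attack.

    electrophile + protic impurity → quenched substrate (k1 = 0.23 M⁻¹ h⁻¹)
    electrophile ⇌ dormant form (K2 = 22, k2 = 0.016 h⁻¹)
    nucleophile + acid set free ⇌ protonated nucleophile, settled at all times (K3 = 2000 M⁻¹)
    electrophile + nucleophile → acid set free + product (k4 = 1.1 M⁻¹ h⁻¹)

all flasks: electrophile 0.20 M; protic impurity 0.200 M; time 12 h

| flask | nucleophile |
|---|---|
| oak | 1.20 equiv |
| cedar | 1.60 equiv |
| elm | 2.00 equiv |

- part of the electrophile that has reacted at the end, oak
- part of the electrophile that has reacted at the end, cedar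
- part of the electrophile that has reacted at the end, elm
- what raising the equivalents of nucleophile from its lowest to its highest value here does to the part of the electrophile that has reacted (changes below 5 percentage points count as none) (it falls / no change / it rises)

- what has gone from electrophile into another species counts as reacted, even if it can come back
- run time (oak): 12 h

1. Oak looked safe to me, with 1.20 equiv of nucleophile, an excess on paper, and a run of 4.62 half-lives of the main step, whose 2.6 h as charged is shorter than the 15 h of the quench.

2. But the equilibrium constant of the pairing times the nucleophile charged in oak came to 480, so at the start nearly all of each acid set free would take a nucleophile with it, and I priced each product at two nucleophile.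

3. At that price oak could pay for 0.600 of the electrophile charged, cedar for 0.800 and elm for 1.00, and this fraction, the equivalents divided by two, I called the ceiling. Elm was my zero, the even case, while in oak and cedar the nucleophile was the limiting reagent.

4. The electrophile above the ceiling could still leave by the side steps, and with the protic impurity held at its charge their rate constants summed to 0.0620 h⁻¹; that overstated the loss, since the impurity is used up as it quenches, so over 12 h this electrophile kept at least 0.475 of itself.

5. That gave me 81.0 % reacted for oak, 90.5 % for cedar and 100 % for elm, and I took the elm figure as too high, since it counts the main step as finished.

6. The forecast gave 80.5 %, 88.5 % and 93.5 %, so that it rises, on the ground that each product frees an acid that “ties up a second nucleophile almost completely”; for elm it stood lower than my figure.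

7. The simulation gave 81.0 %, 88.7 % and 93.9 %, so that it rises, by 13 percentage points from oak to elm, and the difference in equivalents of nucleophile is the main reason.

The pairing was part of what held oak back: without it, oak reached 91.6 % reacted and not 81.0 %. Oak's product stood at 53.2 % after 12.0 h and at 58.7 % after 120 h, beneath its ceiling of 0.600. The neighbour of cedar with 0.400 equiv of nucleophile has a ceiling of 0.200, which with the same side steps gives 62.0 % reacted; that flask reached 59.9 %, with its product at 19.7 %.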